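The route rests on a [3+3] annulation that builds ring B onto a pre-formed, enantiopure ring A (labdane numbering). Ring B carries the C6 oxygen and the tetrasubstituted C8=C9 alkene in a 1,3-relationship across C7, so C6–C7–C8 (with C17) is recognised as crotonaldehyde turned into a γ-silyloxyallyl phosphorus ylide. In one flask its C6 adds to C5 of a ring-A alkylidene β-keto ester and its C8 olefinates the C9 ketone on the quaternary C10, giving the decalin with C6 as an enol ether; the enolate left at C4 is methylated in the same pot. The precursor is a monocyclic 4-acyl-4-methylcyclohexenone ester made by an asymmetric Diels–Alder reaction.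

Key step: step 6

Remark: labdane numbering is used throughout (ring A = C1–C5 and C10, ring B = C5–C10, C17 on C8, C18 (α) and C19 (β) on C4, C20 on C10, side chain C11–C16); the (R,R)-TADDOL is assumed to deliver the (S)-quaternary centre of 3, otherwise its antipode is used.

Step 1
Reactants: 1 (E)-3-[(tert-butyldimethylsilyl)oxy]-N,N-dimethylbuta-1,3-dien-1-amine, 2 methacrolein
Product: 3 (1S,2R)-2-(dimethylamino)-1-methyl-4-[(tert-butyldimethylsilyl)oxy]cyclohex-3-ene-1-carbaldehyde
Conditions: (R,R)-1-naphthyl-TADDOL (20 mol %), toluene, −80 °C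
Reagents that add atoms: none
Why: Hydrogen-bond-catalysed asymmetric Diels–Alder reaction of the amino siloxy diene with the α-substituted acrolein should give the endo adduct with the amine next to and the siloxy group para to the quaternary carbon (future C10), whose S configuration is set by the chiral diol shielding one face of the bound aldehyde.

Step 2
Reactants: 3 (1S,2R)-2-(dimethylamino)-1-methyl-4-[(tert-butyldimethylsilyl)oxy]cyclohex-3-ene-1-carbaldehyde, 4 2-(2-bromoethyl)-2-methyl-1,3-dioxolane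
Product: 7 (4S)-4-[(1RS)-1-hydroxy-3-(2-methyl-1,3-dioxolan-2-yl)propyl]-4-methylcyclohex-2-en-1-one, via Grignard reagent 5 (not isolated), via carbinol silyl enol ether 6 (not isolated)
Conditions: 4, Mg, THF, 25 °C; 3, −78 → 0 °C; H2O; then HF·pyridine, THF, 0 °C
Reagents that add atoms: none
Why: Grignard addition to the aldehyde (future C9) while the enone is still masked, followed by cleavage of the silyl enol ether and β-elimination of dimethylamine, should unveil the 4,4-disubstituted cyclohexenone with the dioxolane intact; the carbinol configuration is irrelevant.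

Step 3
Reactants: 7 (4S)-4-[(1RS)-1-hydroxy-3-(2-methyl-1,3-dioxolan-2-yl)propyl]-4-methylcyclohex-2-en-1-one
Product: 8 (4S)-4-methyl-4-[3-(2-methyl-1,3-dioxolan-2-yl)propanoyl]cyclohex-2-en-1-one
Conditions: Dess–Martin periodinane, NaHCO3, CH2Cl2, 0 → 25 °C
Reagents that add atoms: none
Why: Dess–Martin oxidation of the secondary carbinol should give the C9 ketone without touching the enone or the ketal, and it removes the C9 epimer mixture.

Step 4
Reactants: 8 (4S)-4-methyl-4-[3-(2-methyl-1,3-dioxolan-2-yl)propanoyl]cyclohex-2-en-1-one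
Product: 9 (4S)-2-iodo-4-methyl-4-[3-(2-methyl-1,3-dioxolan-2-yl)propanoyl]cyclohex-2-en-1-one
Conditions: I2, pyridine, CH2Cl2, 0 → 25 °C
Reagents that add atoms: iodine, II
Why: α-Iodination of the enone by the iodine/pyridine protocol (conjugate addition of pyridine, iodination of the enolate, elimination) is selective for the enone α-carbon, the future C4.

Step 5
Reactants: 9 (4S)-2-iodo-4-methyl-4-[3-(2-methyl-1,3-dioxolan-2-yl)propanoyl]cyclohex-2-en-1-one
Product: 10 methyl (3S)-3-methyl-3-[3-(2-methyl-1,3-dioxolan-2-yl)propanoyl]-6-oxocyclohex-1-ene-1-carboxylate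
Conditions: Pd(OAc)2 (5 mol %), PPh3, CO (1 atm), MeOH, Et3N, DMF, 60 °C
Reagents that add atoms: carbon monoxide, [C-]#[O+]; methanol, CO
Why: Palladium-catalysed methoxycarbonylation of the vinyl iodide installs the C19 ester and makes C5 a doubly activated Michael acceptor that cannot tautomerise because C10 is quaternary.

Step 6
Reactants: 10 methyl (3S)-3-methyl-3-[3-(2-methyl-1,3-dioxolan-2-yl)propanoyl]-6-oxocyclohex-1-ene-1-carboxylate, 11 (E)-but-2-enal (crotonaldehyde)
Product: 17 methyl 6-[(tert-butyldimethylsilyl)oxy]-13,13-(ethylenedioxy)-3-oxo-14,15-dinorlabda-6,8-dien-19-oate, via phosphonium triflate 12 (not isolated), via allyl ylide 13 (not isolated), via zwitterionic Michael adduct 14 (not isolated), via enolate ylide 15 (not isolated), via bicyclic potassium enolate 16 (not isolated)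
Conditions: 11, PPh3, TBSOTf, THF, 25 °C; n-BuLi, −78 °C; 10, −78 → −20 °C; KOt-Bu, then 65 °C; MeI, 0 °C
Reagents that add atoms: tert-butyldimethylsilyl triflate, CC(C)(C)[Si](C)(C)OS(=O)(=O)C(F)(F)F; iodomethane, CI
Why: Proposed new method: phosphoniosilylation of crotonaldehyde gives the γ-silyloxyallyl phosphonium salt, whose ylide should add through its oxygen-bearing γ-carbon (C6) to C5 of the alkylidene β-keto ester (Michael addition), after which KOt-Bu regenerates the allyl ylide and its phosphorus-bearing carbon (C8) olefinates the C9 ketone (intramolecular Wittig reaction), so that the C5–C6 single bond and the C8=C9 double bond arise in one flask; the closest known reaction types are the cyclohexadiene annulation of enones with allylidenetriphenylphosphoranes (γ-Michael addition, then intramolecular Wittig) and the phosphoniosilylation–Wittig β-functionalisation of enones, here transferred to an acceptor and a ketone that are not conjugated but 1,3-disposed on the quaternary C10. Ring B is the only ring closed, by a six-membered intramolecular Wittig olefination that completes the [3+3] annulation of C6–C7–C8 from 11 onto C5–C10–C9 of 10. C5 should be set by axial attack of the ylide anti to the pseudoaxial acyl group on C10, which places C6 trans to C9 and leads to the trans ring fusion. C4 is set by methylation of the β-keto ester enolate from the α-face, anti to the axial C10 methyl group, which leaves the ester (C19) axial. The step needs γ- over α-attack of the ylide, secured by the shielding of the phosphorus-bearing carbon by PPh3 and its methyl group, and olefination of C9 instead of C3, secured because C3 stays locked as the unreactive β-keto ester enolate until MeI is added.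

Step 7
Reactants: 17 methyl 6-[(tert-butyldimethylsilyl)oxy]-13,13-(ethylenedioxy)-3-oxo-14,15-dinorlabda-6,8-dien-19-oate
Product: 18 methyl 13,13-(ethylenedioxy)-3,6-dioxo-14,15-dinorlabd-8-en-19-oate
Conditions: HF·pyridine, pyridine, THF, −20 → 0 °C
Reagents that add atoms: none
Why: Cleavage of the silyl dienol ether with kinetic protonation at C7, the α-carbon of the dienol, should give the β,γ-unsaturated 6-ketone with the C8=C9 bond left in place (silyl enol ether hydrolysis).

Step 8
Reactants: 18 methyl 13,13-(ethylenedioxy)-3,6-dioxo-14,15-dinorlabd-8-en-19-oate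
Product: 20 13,13-(ethylenedioxy)-14,15-dinorlabd-8-ene-3α,6β,19-triol, via 3α-hydroxy keto ester 19 (not isolated)
Conditions: K[BH(s-Bu)3], THF, −78 °C; then LiAlH4, −78 → 25 °C
Reagents that add atoms: none
Why: Hydride reductions under steric approach control: the bulky borohydride should attack the C3 ketone equatorially to give the axial 3α-alcohol, and LiAlH4 then reduces the C6 ketone from the open α-face (the β-face is blocked by C19 and C20) and the C19 ester, by way of the 19,6β-lactone, to the primary alcohol.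

Step 9
Reactants: 20 13,13-(ethylenedioxy)-14,15-dinorlabd-8-ene-3α,6β,19-triol
Product: 21 19-[(tert-butyldimethylsilyl)oxy]-13,13-(ethylenedioxy)-14,15-dinorlabd-8-ene-3α,6β-diol
Conditions: TBSCl, imidazole, DMF, 0 °C
Reagents that add atoms: tert-butyldimethylsilyl chloride, CC(C)(C)[Si](C)(C)Cl
Why: Silylation should be selective for the primary 19-hydroxyl over the two hindered axial secondary hydroxyls.

Step 10
Reactants: 21 19-[(tert-butyldimethylsilyl)oxy]-13,13-(ethylenedioxy)-14,15-dinorlabd-8-ene-3α,6β-diol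
Product: 22 19-[(tert-butyldimethylsilyl)oxy]-13,13-(ethylenedioxy)-14,15-dinorlabd-8-ene-3α,6β-diyl bis(3-methylbutanoate)
Conditions: 3-methylbutanoyl chloride, DMAP, pyridine, CH2Cl2, 40 °C
Reagents that add atoms: 3-methylbutanoyl chloride, CC(C)CC(=O)Cl
Why: DMAP-catalysed acylation with the acid chloride under forcing conditions should esterify both axial secondary alcohols with retention at C3 and C6.

Step 11
Reactants: 22 19-[(tert-butyldimethylsilyl)oxy]-13,13-(ethylenedioxy)-14,15-dinorlabd-8-ene-3α,6β-diyl bis(3-methylbutanoate)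
Product: 23 19-[(tert-butyldimethylsilyl)oxy]-13-oxo-14,15-dinorlabd-8-ene-3α,6β-diyl bis(3-methylbutanoate)
Conditions: PPTS, acetone/H2O, 50 °C
Reagents that add atoms: water, O
Why: Mild acid-catalysed ketal hydrolysis frees the C13 methyl ketone, while the primary silyl ether and the esters should persist.

Step 12
Reactants: 23 19-[(tert-butyldimethylsilyl)oxy]-13-oxo-14,15-dinorlabd-8-ene-3α,6β-diyl bis(3-methylbutanoate)
Product: 24 tert-butyl (13E)-19-[(tert-butyldimethylsilyl)oxy]-3α,6β-bis(3-methylbutanoyloxy)labda-8,13-dien-15-oate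
Conditions: tert-butyl 2-(diethoxyphosphoryl)acetate, NaH, THF, 0 → 50 °C
Reagents that add atoms: tert-butyl 2-(diethoxyphosphoryl)acetate, CCOP(=O)(OCC)CC(=O)OC(C)(C)C
Why: Horner–Wadsworth–Emmons olefination of the unhindered methyl ketone should give mainly the (13E)-enoate, the minor Z isomer to be removed by chromatography.

Step 13
Reactants: 24 tert-butyl (13E)-19-[(tert-butyldimethylsilyl)oxy]-3α,6β-bis(3-methylbutanoyloxy)labda-8,13-dien-15-oate
Product: 25 (13E)-19-hydroxy-3α,6β-bis(3-methylbutanoyloxy)labda-8,13-dien-15-oic acid (CNP0272110.1)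
Conditions: CF3CO2H, CH2Cl2, H2O (trace), 0 → 25 °C
Reagents that add atoms: none
Why: Acidolysis should cleave the tert-butyl ester (loss of 2-methylpropene) and the primary silyl ether in one operation, while the two isovalerates and the tetrasubstituted alkene are expected to persist.

Compound list
1 | (E)-3-[(tert-butyldimethylsilyl)oxy]-N,N-dimethylbuta-1,3-dien-1-amine | C=C(O[Si](C)(C)C(C)(C)C)/C=C/N(C)C | starting material
2 | methacrolein (2-methylprop-2-enal) | CC(=C)C=O | starting material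
3 | (1S,2R)-2-(dimethylamino)-1-methyl-4-[(tert-butyldimethylsilyl)oxy]cyclohex-3-ene-1-carbaldehyde (endo adduct) | O=C[C@@]1(C)CCC(O[Si](C)(C)C(C)(C)C)=C[C@H]1N(C)C | intermediate
4 | 2-(2-bromoethyl)-2-methyl-1,3-dioxolane | CC1(CCBr)OCCO1 | starting material
5 | [2-(2-methyl-1,3-dioxolan-2-yl)ethyl]magnesium bromide | CC1(CC[Mg]Br)OCCO1 | intermediate (not isolated)
6 | 1-[(1S,2R)-2-(dimethylamino)-1-methyl-4-[(tert-butyldimethylsilyl)oxy]cyclohex-3-en-1-yl]-3-(2-methyl-1,3-dioxolan-2-yl)propan-1-ol (carbinol epimers) | OC(CCC3(C)OCCO3)[C@@]1(C)CCC(O[Si](C)(C)C(C)(C)C)=C[C@H]1N(C)C | intermediate (not isolated)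
7 | (4S)-4-[(1RS)-1-hydroxy-3-(2-methyl-1,3-dioxolan-2-yl)propyl]-4-methylcyclohex-2-en-1-one | OC(CCC2(C)OCCO2)[C@@]1(C)CCC(=O)C=C1 | intermediate
8 | (4S)-4-methyl-4-[3-(2-methyl-1,3-dioxolan-2-yl)propanoyl]cyclohex-2-en-1-one | O=C(CCC2(C)OCCO2)[C@@]1(C)CCC(=O)C=C1 | intermediate
9 | (4S)-2-iodo-4-methyl-4-[3-(2-methyl-1,3-dioxolan-2-yl)propanoyl]cyclohex-2-en-1-one | O=C(CCC2(C)OCCO2)[C@@]1(C)CCC(=O)C(I)=C1 | intermediate
10 | methyl (3S)-3-methyl-3-[3-(2-methyl-1,3-dioxolan-2-yl)propanoyl]-6-oxocyclohex-1-ene-1-carboxylate | O=C(CCC2(C)OCCO2)[C@@]1(C)CCC(=O)C(C(=O)OC)=C1 | intermediate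
11 | (E)-but-2-enal (crotonaldehyde) | C/C=C/C=O | starting material
12 | {4-[(tert-butyldimethylsilyl)oxy]but-3-en-2-yl}triphenylphosphonium triflate (racemic, enol ether geometry not controlled, drawn E) | CC(/C=C/O[Si](C)(C)C(C)(C)C)[P+](c1ccccc1)(c1ccccc1)c1ccccc1.[O-]S(=O)(=O)C(F)(F)F | intermediate (not isolated)
13 | {4-[(tert-butyldimethylsilyl)oxy]but-3-en-2-ylidene}triphenylphosphorane | CC(/C=C/O[Si](C)(C)C(C)(C)C)=P(c1ccccc1)(c1ccccc1)c1ccccc1 | intermediate (not isolated)
14 | zwitterionic Michael adduct: C3 enolate of the β-keto ester with the C5–C6 bond formed and a vinylphosphonium at C8 (5α-H, C6 epimers) | O=C(CCC3(C)OCCO3)[C@@]2(C)CCC([O-])=C(C(=O)OC)[C@@H]2C(O[Si](C)(C)C(C)(C)C)C=C(C)[P+](c1ccccc1)(c1ccccc1)c1ccccc1 | intermediate (not isolated)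
15 | potassium enolate of 14 after deprotonation at C6 (allyl ylide at C8) | O=C(CCC3(C)OCCO3)[C@@]2(C)CCC([O-])=C(C(=O)OC)[C@@H]2C(O[Si](C)(C)C(C)(C)C)=CC(C)=P(c1ccccc1)(c1ccccc1)c1ccccc1.[K+] | intermediate (not isolated)
16 | potassium C3 enolate of methyl 6-[(tert-butyldimethylsilyl)oxy]-13,13-(ethylenedioxy)-3-oxo-18,14,15-trinorlabda-6,8-dien-19-oate (5α-H, 10β-Me) | CC1=C(CCC3(C)OCCO3)[C@@]2(C)CCC([O-])=C(C(=O)OC)[C@@H]2C(O[Si](C)(C)C(C)(C)C)=C1.[K+] | intermediate (not isolated)
17 | methyl 6-[(tert-butyldimethylsilyl)oxy]-13,13-(ethylenedioxy)-3-oxo-14,15-dinorlabda-6,8-dien-19-oate (5α-H, 10β-Me, 4α-Me, 4β-CO2Me) | CC1=C(CCC3(C)OCCO3)[C@@]2(C)CCC(=O)[C@](C)(C(=O)OC)[C@@H]2C(O[Si](C)(C)C(C)(C)C)=C1 | intermediate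
18 | methyl 13,13-(ethylenedioxy)-3,6-dioxo-14,15-dinorlabd-8-en-19-oate | CC1=C(CCC3(C)OCCO3)[C@@]2(C)CCC(=O)[C@](C)(C(=O)OC)[C@@H]2C(=O)C1 | intermediate
19 | methyl 13,13-(ethylenedioxy)-3α-hydroxy-6-oxo-14,15-dinorlabd-8-en-19-oate | CC1=C(CCC3(C)OCCO3)[C@@]2(C)CC[C@@H](O)[C@](C)(C(=O)OC)[C@@H]2C(=O)C1 | intermediate (not isolated)
20 | 13,13-(ethylenedioxy)-14,15-dinorlabd-8-ene-3α,6β,19-triol | CC1=C(CCC3(C)OCCO3)[C@@]2(C)CC[C@@H](O)[C@](C)(CO)[C@@H]2[C@H](O)C1 | intermediate
21 | 19-[(tert-butyldimethylsilyl)oxy]-13,13-(ethylenedioxy)-14,15-dinorlabd-8-ene-3α,6β-diol | CC1=C(CCC3(C)OCCO3)[C@@]2(C)CC[C@@H](O)[C@](C)(CO[Si](C)(C)C(C)(C)C)[C@@H]2[C@H](O)C1 | intermediate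
22 | 19-[(tert-butyldimethylsilyl)oxy]-13,13-(ethylenedioxy)-14,15-dinorlabd-8-ene-3α,6β-diyl bis(3-methylbutanoate) | CC1=C(CCC3(C)OCCO3)[C@@]2(C)CC[C@@H](OC(=O)CC(C)C)[C@](C)(CO[Si](C)(C)C(C)(C)C)[C@@H]2[C@H](OC(=O)CC(C)C)C1 | intermediate
23 | 19-[(tert-butyldimethylsilyl)oxy]-13-oxo-14,15-dinorlabd-8-ene-3α,6β-diyl bis(3-methylbutanoate) | CC1=C(CCC(C)=O)[C@@]2(C)CC[C@@H](OC(=O)CC(C)C)[C@](C)(CO[Si](C)(C)C(C)(C)C)[C@@H]2[C@H](OC(=O)CC(C)C)C1 | intermediate
24 | tert-butyl (13E)-19-[(tert-butyldimethylsilyl)oxy]-3α,6β-bis(3-methylbutanoyloxy)labda-8,13-dien-15-oate | CC1=C(CC/C(C)=C/C(=O)OC(C)(C)C)[C@@]2(C)CC[C@@H](OC(=O)CC(C)C)[C@](C)(CO[Si](C)(C)C(C)(C)C)[C@@H]2[C@H](OC(=O)CC(C)C)C1 | intermediate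
25 | (13E)-19-hydroxy-3α,6β-bis(3-methylbutanoyloxy)labda-8,13-dien-15-oic acid (CNP0272110.1) | CC1=C(CC/C(C)=C/C(=O)O)[C@@]2(C)CC[C@@H](OC(=O)CC(C)C)[C@](C)(CO)[C@@H]2[C@H](OC(=O)CC(C)C)C1 | target

Total step count: 13. Longest linear sequence: 13 steps (1 + 2 → 25).

Steps most likely to fail

Step 6 (key step, proposed new method). The ylide may attack through its phosphorus-bearing carbon, leading to cyclopropanation or simple olefination. Olefination of the hindered C9 ketone to a tetrasubstituted alkene may stall. Facial selectivity at C5 may be poor. Fallback with known chemistry, from 10 back to 18: lithiated 2-(2-methylprop-2-en-1-yl)-1,3-dithiane F1 (made from 1,3-dithiane, n-BuLi and 3-chloro-2-methylpropene) is added in conjugate fashion to 10 to give the Michael adduct β-keto ester F2. Its potassium enolate (KN(SiMe3)2), which protects C3, is methylenated at the C9 ketone with Ph3P=CH2 and then C-methylated with MeI to give the bis(1,1-disubstituted alkene) F3. Ring-closing metathesis with the second-generation Hoveyda–Grubbs catalyst (toluene, 100 °C) closes ring B with the tetrasubstituted C8=C9 bond to give the dithioketal F4. Hydrolysis of the dithiane (MeI, CaCO3, aqueous MeCN) returns to 18.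

Step 7. The C8=C9 bond may migrate into conjugation with the new C6 ketone during or after unmasking, and a cis-fused fraction from step 6 would be carried along. Fallback, from 17 back to 18: 17 is desilylated and deliberately equilibrated (HF·pyridine, then DBU) to the thermodynamic, trans-fused conjugated enone, methyl 13,13-(ethylenedioxy)-3,6-dioxo-14,15-dinorlabd-7-en-19-oate F5. Its potassium dienolate (KOt-Bu, THF, −78 °C) is then protonated kinetically at C7 with AcOH (deconjugative protonation), which returns to 18 and also corrects the ring fusion.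

Step 8. Hydride delivery to C3 may show poor facial selectivity, giving the equatorial 3β-alcohol, and the basic borohydride may enolise the C6 ketone. Fallback, from 18 back to 20: NaBH4 reduces both ketones of 18 from their open faces and the 6β-alkoxide lactonises, giving the 3β-hydroxy 19,6β-lactone F6. Triflation (Tf2O, pyridine) gives the 3β-triflate F7, and displacement with KNO2 in DMF (nitrite-mediated inversion) gives the 3α-hydroxy 19,6β-lactone F8, which LiAlH4 opens to 20.

Further compounds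
F1 | step 6 | 2-(2-methylprop-2-en-1-yl)-1,3-dithiane | C=C(C)CC1SCCCS1
F2 | step 6 | methyl (2S,3S)-3-methyl-2-[2-(2-methylprop-2-en-1-yl)-1,3-dithian-2-yl]-3-[3-(2-methyl-1,3-dioxolan-2-yl)propanoyl]-6-oxocyclohexane-1-carboxylate (C1 epimers/enol; ring positions 2 and 3 are the future C5 and C10) | O=C(CCC3(C)OCCO3)[C@@]2(C)CCC(=O)C(C(=O)OC)[C@@H]2C1(CC(C)=C)SCCCS1
F3 | step 6 | methyl (1R,2R,3S)-1,3-dimethyl-2-[2-(2-methylprop-2-en-1-yl)-1,3-dithian-2-yl]-3-[4-(2-methyl-1,3-dioxolan-2-yl)but-1-en-2-yl]-6-oxocyclohexane-1-carboxylate (future C4, C5 and C10 as in 18) | C=C(CCC3(C)OCCO3)[C@@]2(C)CCC(=O)[C@](C)(C(=O)OC)[C@@H]2C1(CC(C)=C)SCCCS1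
F4 | step 6 | methyl 13,13-(ethylenedioxy)-3-oxo-6,6-(propane-1,3-diyldisulfanediyl)-14,15-dinorlabd-8-en-19-oate | CC1=C(CCC3(C)OCCO3)[C@@]2(C)CCC(=O)[C@](C)(C(=O)OC)[C@@H]2C2(C1)SCCCS2
F5 | step 7 | methyl 13,13-(ethylenedioxy)-3,6-dioxo-14,15-dinorlabd-7-en-19-oate (C9 epimers) | O=C1C=C(C)C(CCC3(C)OCCO3)[C@@]2(C)CCC(=O)[C@](C)(C(=O)OC)[C@H]12
F6 | step 8 | 13,13-(ethylenedioxy)-3β-hydroxy-14,15-dinorlabd-8-en-19,6β-olide | CC1=C(CCC4(C)OCCO4)[C@@]2(C)CC[C@H](O)[C@]3(C)C(=O)O[C@H](C1)[C@H]23
F7 | step 8 | 13,13-(ethylenedioxy)-3β-[(trifluoromethanesulfonyl)oxy]-14,15-dinorlabd-8-en-19,6β-olide | CC1=C(CCC4(C)OCCO4)[C@@]2(C)CC[C@H](OS(=O)(=O)C(F)(F)F)[C@]3(C)C(=O)O[C@H](C1)[C@H]23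
F8 | step 8 | 13,13-(ethylenedioxy)-3α-hydroxy-14,15-dinorlabd-8-en-19,6β-olide | CC1=C(CCC4(C)OCCO4)[C@@]2(C)CC[C@@H](O)[C@]3(C)C(=O)O[C@H](C1)[C@H]23
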